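**Plan**
- Retrosynthetic cuts, in order: the two acetates. Then C8=C17 and C14=C15 (one twofold Wittig methylenation), C12=C13 (cross-metathesis) and C7–C8 (ring B). Then C9–C11 (enolate allylation), C9–C10 and C5–C6 (two Claisen rearrangements), and C3–C4 with C5=C10 (Michael/aldol spiroannulation of ring A).
- Enabling feature: in ring B the exocyclic-methylene carbon C8 can be carried at carbonyl level, and its ring neighbour C7 is an unbranched, non-stereogenic CH2. Opening C7–C8 leaves ring A with two trans arms (C5–C6–C7 and C10–C9–C8). C9 is then the only enolisable carbon, so the C7/C9 ambiguity of a C8 decalone never arises.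
- Forward order: ring A first (C4 spiro-acetonide enone), then the C5 arm, the C10 arm and the C9 allyl group. Ring B closes by iodine–lithium exchange and acylation. The dienyl chain and the diacetate come last.
- Stereochemistry: an oxazaborolidine reduction sets C1–OH, which a Johnson–Claisen shift relays to C5. A second reduction sets C2–OH, which an Ireland–Claisen shift relays to quaternary C10. C9 is set by base equilibration next to the C8 ketone, and the 12E alkene by cross-metathesis.

Key step: step 16

Convention: labdane numbering is used for every intermediate. Ring A is C1–C5 and C10; ring B is C5–C10; C17 is the exocyclic methylene; C18 and C19 are the oxymethyl carbons on C4; C20 is the angular methyl. The target SMILES corresponds to 5S,9R,10S,12E, which is the ent-labdane series.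
Assumption: acetonide alcohol 1 is taken as a catalogue compound.

Step 1
Reactants: 1 (2,2-dimethyl-1,3-dioxan-5-yl)methanol
Product: 2 2,2-dimethyl-1,3-dioxane-5-carbaldehyde
Conditions: TEMPO (10 mol %), PhI(OAc)2 (1.1 equiv), CH2Cl2, rt
Reagents that add atoms: none
Why: TEMPO (oxoammonium) oxidation of a primary alcohol stops at the aldehyde under nearly neutral, non-aqueous conditions, so the acetonide stays on and the β-alkoxy aldehyde is not exposed to base.

Step 2
Reactants: 2 2,2-dimethyl-1,3-dioxane-5-carbaldehyde; 3 ethyl vinyl ketone (pent-1-en-3-one)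
Product: 5 spiro enone 3,3,8-trimethyl-2,4-dioxaspiro[5.5]undec-7-en-9-one (C1 ketone; C5=C10 alkene; C20 on C10; C4 spiro), via keto aldehyde 4 (not isolated)
Conditions: 2 added slowly to 3 (1.3 equiv), KOH (15 mol %), EtOH, 0 °C to rt; then 50 °C
Reagents that add atoms: none
Why: Robinson-type spiroannulation of an α-branched aldehyde: catalytic hydroxide triggers Michael addition to 3 (C3–C4 bond, after which quaternary C4 can no longer lose a β-alkoxide), and the C10 enolate of 4, the only one that reaches the formyl group through a six-membered ring, closes ring A by aldol condensation without forming a stereocentre.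

Step 3
Reactants: 5 spiro enone
Product: 6 (1S)-allylic alcohol (9S)-3,3,8-trimethyl-2,4-dioxaspiro[5.5]undec-7-en-9-ol
Conditions: (R)-2-methyl-CBS-oxazaborolidine (10 mol %), BH3·SMe2 (0.7 equiv), THF, −20 °C; MeOH quench
Reagents that add atoms: none
Why: Corey–Bakshi–Shibata reduction: the methyl-bearing alkene arm is the large substituent of the ketone, so the (R)-catalyst should deliver hydride to the face that gives the (1S)-carbinol, the source of all absolute configuration.

Step 4
Reactants: 6 (1S)-allylic alcohol; 7 triethyl orthoacetate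
Product: 9 (5S)-ester ethyl [(7S)-3,3,8-trimethyl-2,4-dioxaspiro[5.5]undec-8-en-7-yl]acetate, via ketene acetal 8 (not isolated)
Conditions: 7 (8 equiv), EtCO2H (10 mol %), 140 °C, EtOH distilled off
Reagents that add atoms: none
Why: Johnson–Claisen rearrangement: orthoester exchange and loss of ethanol give 8, whose suprafacial [3,3] shift forms C5–C6 on the ring face that carried the C1–O bond, so 1S is relayed to 5S while the alkene moves to C1=C10.

Step 5
Reactants: 9 (5S)-ester
Product: 10 (5S)-alcohol 2-[(7S)-3,3,8-trimethyl-2,4-dioxaspiro[5.5]undec-8-en-7-yl]ethanol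
Conditions: LiAlH4, Et2O, 0 °C
Reagents that add atoms: none
Why: Standard LiAlH4 reduction of an ester to the primary alcohol (C7–OH), to which the acetonide and the trisubstituted alkene are inert.

Step 6
Reactants: 10 (5S)-alcohol
Product: 11 tert-butyldimethylsilyl ether of 10 (C7–OTBS)
Conditions: TBSCl, imidazole, CH2Cl2, rt
Reagents that add atoms: tert-butyldimethylsilyl chloride, CC(C)(C)[Si](C)(C)Cl
Why: Silylation of the primary alcohol gives an ether that withstands the oxidation, the amide bases and the hydrogenation ahead, and that leaves with fluoride without touching the acetonide.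

Step 7
Reactants: 11 silyl ether
Product: 12 (5S)-enone (11 with C2 oxidised to the ketone; C2=O conjugated to C1=C10)
Conditions: Rh2(cap)4 (dirhodium tetrakis(caprolactamate), 1 mol %), t-BuOOH (70% in water, 6 equiv), K2CO3 (0.5 equiv), CH2Cl2, rt to 40 °C
Reagents that add atoms: tert-butyl hydroperoxide, CC(C)(C)OO
Why: Allylic C–H oxidation with t-BuOOH under dirhodium catalysis: C2 is the only allylic methylene (C5–H is tertiary and shielded by quaternary C4, C20 is a methyl group), which is the selectivity known from the oxidation of α-ionone-type rings to their 3-oxo derivatives.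

Step 8
Reactants: 12 (5S)-enone
Product: 13 (2R,5S)-allylic alcohol (C2–OH trans to the C5 arm)
Conditions: (S)-2-methyl-CBS-oxazaborolidine (20 mol %), BH3·SMe2 (0.7 equiv), THF, −30 °C; MeOH quench
Reagents that add atoms: none
Why: Second Corey–Bakshi–Shibata reduction under reagent control: with the C1=C10 arm as the large group the (S)-catalyst should give the (2R)-alcohol, and any material of the wrong enantiomeric series ends up as a separable diastereomer.

Step 9
Reactants: 13 (2R,5S)-allylic alcohol
Product: 14 (2R,5S)-allylic acetate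
Conditions: Ac2O, Et3N, DMAP (5 mol %), CH2Cl2, 0 °C to rt
Reagents that add atoms: acetic anhydride, CC(=O)OC(C)=O
Why: DMAP-catalysed acetylation installs, with retention at C2, the two carbons that become C8 and C9.

Step 10
Reactants: 14 (2R,5S)-allylic acetate
Product: 18 (5S,10R)-acid (ring A with C1=C2; C10 bears C20 and CH2CO2H; C5 bears CH2CH2OTBS; the two arms trans), via lithium enolate 15 (not isolated), via silyl ketene acetal 16 (not isolated), via silyl ester 17 (not isolated)
Conditions: LiN(i-Pr)2 (1.3 equiv), THF, −78 °C; TBSCl, DMPU, −78 to 65 °C; then K2CO3, MeOH–H2O, rt, work-up at pH 5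
Reagents that add atoms: none
Why: Ireland–Claisen rearrangement: the O-silyl ketene acetal 16 shifts suprafacially from the pseudoaxial C2–O bond to C10, so C9–C10 forms on the face opposite to the pseudoaxial C5 arm and 2R is relayed to the quaternary centre, the alkene moves to C1=C2, and carbonate hydrolysis frees the acid from 17 without loss of the silyl ether.

Step 11
Reactants: 18 (5S,10R)-acid
Product: 19 (5S,10S)-saturated acid (same spatial arrangement; descriptor changes with the priorities)
Conditions: H2 (1 atm), 10% Pd/C, EtOAc, rt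
Reagents that add atoms: none
Why: Heterogeneous hydrogenation saturates the only alkene, the cis-disubstituted C1=C2 bond, before any alkene of the target is in place, and touches no stereocentre.

Step 12
Reactants: 19 (5S,10S)-saturated acid
Product: 21 (5S,10S)-N-methoxy-N-methylamide, via acyl imidazole 20 (not isolated)
Conditions: 1,1'-carbonyldiimidazole (1.2 equiv), CH2Cl2, rt; then MeNH(OMe)·HCl (1.5 equiv), rt
Reagents that add atoms: N,O-dimethylhydroxylamine hydrochloride, CNOC.Cl
Why: Amide formation through the acyl imidazole is mild enough for the silyl ether and the acetonide, and gives the N-methoxy-N-methylamide that will later accept exactly one carbanion.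

Step 13
Reactants: 21 (5S,10S)-N-methoxy-N-methylamide; 22 allyl bromide
Product: 24 9-allyl amide (5S,10R; both C9 epimers), via lithium amide enolate 23 (not isolated)
Conditions: LiN(i-Pr)2 (1.2 equiv), THF, −78 °C; 22 (2 equiv), DMPU, −78 to −40 °C
Reagents that add atoms: none
Why: Alkylation of the Z lithium amide enolate with a reactive allylic bromide forms C9–C11 at the only enolisable carbon of the molecule, and the facial bias next to C10 is not relied upon because both C9 epimers converge in step 17.

Step 14
Reactants: 24 9-allyl amide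
Product: 25 hydroxy amide (C7–OH; both C9 epimers)
Conditions: n-Bu4NF, THF, 0 °C to rt
Reagents that add atoms: none
Why: Fluoride cleaves the primary silyl ether selectively, while the amide, the acetonide and the alkene are untouched.

Step 15
Reactants: 25 hydroxy amide
Product: 26 iodo amide (ring A with C4 spiro-acetonide; CH2CH2I on C5; CH(allyl)C(=O)N(OMe)Me on C10; 5S,10R; both C9 epimers)
Conditions: PPh3, I2, imidazole, CH2Cl2, 0 °C, dark
Reagents that add atoms: iodine, [I][I]
Why: Appel-type iodination converts the unhindered primary alcohol by SN2 displacement of its alkoxyphosphonium ion, and the imidazole buffer protects the acetonide.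

Step 16
Reactants: 26 iodo amide
Product: 29 9-allyl trans-decal-8-one acetonide (5S,10R; both C9 epimers), via alkyllithium 27 (not isolated), via lithium chelate 28 (not isolated)
Conditions: t-BuLi (2.1 equiv), pentane–Et2O (3:2), −78 °C, then to 0 °C; aq NH4Cl
Reagents that add atoms: none
Why: t-BuLi attacks the iodine of the primary iodide (exchange through an ate complex), the second equivalent destroys the t-BuI formed, and the primary alkyllithium 27, in which the formerly electrophilic C7 is now nucleophilic, adds to the C8 amide carbonyl to give the O–Li–OMe chelate 28, which collapses to the ketone only on aqueous quench. The closest known reaction type is the intramolecular ketone synthesis by halogen–lithium exchange and acylation with an N-methoxy-N-methylamide (Parham-type cyclisation). Ring B closes in the 6-exo-trig mode, helped by the trans arrangement of the C5 and C10 arms, which are both equatorial on chair ring A and hold C7 close to C8. No stereocentre is created: C5 and C10 lie away from any acidic site and stay as set, and C9 is left for step 17. The step needs chemoselectivity, namely exchange before any attack of t-BuLi on the amide or on C9–H, and a single addition; the first is secured by the very fast exchange of an unhindered primary iodide at −78 °C against a carbonyl group shielded by C9 and quaternary C10, the second by the chelate. The allyl group is too far from C7 to interfere, since carbolithiation would need a seven-membered ring.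

Step 17
Reactants: 29 9-allyl trans-decal-8-one acetonide (both C9 epimers)
Product: 30 (5S,9S,10R)-9-allyl trans-decal-8-one acetonide (allyl equatorial; H9 on the same face as H5)
Conditions: NaOMe (0.3 equiv), MeOH, rt to 40 °C
Reagents that add atoms: none
Why: Base-mediated epimerisation through the C8 enolate: under thermodynamic control the allyl group takes the equatorial position on chair ring B, as in related 1-alkyl-8a-methyl-2-decalones, and this is the C9 configuration of the target.

Step 18
Reactants: 30 (5S,9S,10R)-9-allyl trans-decal-8-one acetonide; 31 methacrolein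
Product: 32 (12E)-keto enal (C12=C13 trisubstituted; C14 aldehyde; C8 ketone)
Conditions: 31 (8 equiv), second-generation Hoveyda–Grubbs catalyst RuCl2(SIMes)(=CH-C6H4-2-O-i-Pr) (5 mol %), CH2Cl2, 40 °C
Reagents that add atoms: none
Why: Olefin cross-metathesis of a terminal alkene with excess methacrolein should give the trisubstituted enal as the E isomer (formyl group trans to C11), with the ketone and the acetonide as spectators.

Step 19
Reactants: 32 (12E)-keto enal
Product: 34 triene acetonide (5S,9R,10S,12E), via keto diene 33 (not isolated)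
Conditions: Ph3PCH3Br (6 equiv), KOt-Bu (5.5 equiv), THF, 32 added at 0 °C, then 60 °C
Reagents that add atoms: methyltriphenylphosphonium bromide, C[P+](c1ccccc1)(c1ccccc1)c1ccccc1.[Br-]
Why: Twofold Wittig methylenation: the unhindered enal reacts first (C14=C15, giving 33) and the hindered C8 ketone reacts on heating (C8=C17), the basic ylide cannot erode C9 because it is already the thermodynamic epimer, and the 12E alkene is not involved.

Step 20
Reactants: 34 triene acetonide
Product: 35 (12E)-ent-labda-8(17),12,14-triene-18,19-diol
Conditions: AcOH–THF–H2O (3:1:1), rt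
Reagents that add atoms: none
Why: Mild acid hydrolysis of the six-membered acetonide, under which dilute acetic acid at room temperature should neither shift the exocyclic C8=C17 alkene nor protonate the diene.

Step 21
Reactants: 35 diol
Product: 36 target (12E)-ent-labda-8(17),12,14-triene-18,19-diyl diacetate (CNP0129553.1)
Conditions: Ac2O, pyridine, DMAP (10 mol %), CH2Cl2, rt
Reagents that add atoms: acetic anhydride, CC(=O)OC(C)=O
Why: DMAP-catalysed acetylation of both primary alcohols on C4 completes the target without touching a stereocentre.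

**Compound list**
1 | (2,2-dimethyl-1,3-dioxan-5-yl)methanol | CC1(C)OCC(CO)CO1 | starting material
2 | 2,2-dimethyl-1,3-dioxane-5-carbaldehyde | CC1(C)OCC(C=O)CO1 | intermediate
3 | ethyl vinyl ketone (pent-1-en-3-one) | C=CC(=O)CC | starting material
4 | 2,2-dimethyl-5-(3-oxopentyl)-1,3-dioxane-5-carbaldehyde | CCC(=O)CCC1(C=O)COC(C)(C)OC1 | intermediate
5 | 3,3,8-trimethyl-2,4-dioxaspiro[5.5]undec-7-en-9-one | CC1=CC2(CCC1=O)COC(C)(C)OC2 | intermediate
6 | (9S)-3,3,8-trimethyl-2,4-dioxaspiro[5.5]undec-7-en-9-ol (1S) | O[C@H]1CCC2(COC(C)(C)OC2)C=C1C | intermediate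
7 | triethyl orthoacetate | CC(OCC)(OCC)OCC | starting material
8 | 1-ethoxyvinyl ether of 6 (ketene acetal) | C=C(OCC)O[C@H]1CCC2(COC(C)(C)OC2)C=C1C | intermediate
9 | ethyl [(7S)-3,3,8-trimethyl-2,4-dioxaspiro[5.5]undec-8-en-7-yl]acetate (5S) | CCOC(=O)C[C@H]1C(C)=CCCC12COC(C)(C)OC2 | intermediate
10 | 2-[(7S)-3,3,8-trimethyl-2,4-dioxaspiro[5.5]undec-8-en-7-yl]ethanol (5S) | OCC[C@H]1C(C)=CCCC12COC(C)(C)OC2 | intermediate
11 | tert-butyldimethylsilyl ether of 10 | CC(C)(C)[Si](C)(C)OCC[C@H]1C(C)=CCCC12COC(C)(C)OC2 | intermediate
12 | (5S)-enone, C2 ketone conjugated to C1=C10 | CC(C)(C)[Si](C)(C)OCC[C@H]1C(C)=CC(=O)CC12COC(C)(C)OC2 | intermediate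
13 | (2R,5S)-allylic alcohol, OH trans to the C5 arm | CC(C)(C)[Si](C)(C)OCC[C@H]1C(C)=C[C@H](O)CC12COC(C)(C)OC2 | intermediate
14 | (2R,5S)-allylic acetate | CC(C)(C)[Si](C)(C)OCC[C@H]1C(C)=C[C@H](OC(C)=O)CC12COC(C)(C)OC2 | intermediate
15 | lithium enolate of 14 | CC(C)(C)[Si](C)(C)OCC[C@H]1C(C)=C[C@H](OC(=C)O[Li])CC12COC(C)(C)OC2 | intermediate
16 | tert-butyldimethylsilyl ketene acetal of 14 | CC(C)(C)[Si](C)(C)OCC[C@H]1C(C)=C[C@H](OC(=C)O[Si](C)(C)C(C)(C)C)CC12COC(C)(C)OC2 | intermediate
17 | tert-butyldimethylsilyl ester of 18 | CC(C)(C)[Si](C)(C)OC(=O)C[C@]1(C)C=CCC2(COC(C)(C)OC2)[C@H]1CCO[Si](C)(C)C(C)(C)C | intermediate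
18 | (5S,10R)-acid with C1=C2 alkene | OC(=O)C[C@]1(C)C=CCC2(COC(C)(C)OC2)[C@H]1CCO[Si](C)(C)C(C)(C)C | intermediate
19 | (5S,10S)-saturated acid | OC(=O)C[C@]1(C)CCCC2(COC(C)(C)OC2)[C@H]1CCO[Si](C)(C)C(C)(C)C | intermediate
20 | acyl imidazole of 19 | O=C(C[C@]1(C)CCCC2(COC(C)(C)OC2)[C@H]1CCO[Si](C)(C)C(C)(C)C)n1ccnc1 | intermediate
21 | (5S,10S)-N-methoxy-N-methylamide | CON(C)C(=O)C[C@]1(C)CCCC2(COC(C)(C)OC2)[C@H]1CCO[Si](C)(C)C(C)(C)C | intermediate
22 | allyl bromide | C=CCBr | starting material
23 | Z lithium enolate of 21 | CON(C)/C(O[Li])=C/[C@]1(C)CCCC2(COC(C)(C)OC2)[C@H]1CCO[Si](C)(C)C(C)(C)C | intermediate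
24 | 9-allyl N-methoxy-N-methylamide, 5S,10R, both C9 epimers | C=CCC(C(=O)N(C)OC)[C@]1(C)CCCC2(COC(C)(C)OC2)[C@H]1CCO[Si](C)(C)C(C)(C)C | intermediate
25 | hydroxy amide, both C9 epimers | C=CCC(C(=O)N(C)OC)[C@]1(C)CCCC2(COC(C)(C)OC2)[C@H]1CCO | intermediate
26 | iodo amide, both C9 epimers (precursor of the key step) | C=CCC(C(=O)N(C)OC)[C@]1(C)CCCC2(COC(C)(C)OC2)[C@H]1CCI | intermediate
27 | C7 alkyllithium | C=CCC(C(=O)N(C)OC)[C@]1(C)CCCC2(COC(C)(C)OC2)[C@H]1CC[Li] | intermediate
28 | chelated lithium hemiaminal at C8 | C=CCC1C(O[Li])(N(C)OC)CC[C@@H]2C3(COC(C)(C)OC3)CCC[C@@]12C | intermediate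
29 | 9-allyl trans-decal-8-one acetonide, 5S,10R, both C9 epimers | C=CCC1C(=O)CC[C@@H]2C3(COC(C)(C)OC3)CCC[C@@]12C | intermediate
30 | (5S,9S,10R)-9-allyl trans-decal-8-one acetonide | C=CC[C@@H]1C(=O)CC[C@@H]2C3(COC(C)(C)OC3)CCC[C@@]12C | intermediate
31 | methacrolein | C=C(C)C=O | starting material
32 | (12E)-keto enal | O=C/C(C)=C/C[C@@H]1C(=O)CC[C@@H]2C3(COC(C)(C)OC3)CCC[C@@]12C | intermediate
33 | (12E)-keto diene | C=C/C(C)=C/C[C@@H]1C(=O)CC[C@@H]2C3(COC(C)(C)OC3)CCC[C@@]12C | intermediate
34 | triene acetonide, 5S,9R,10S,12E | C=C/C(C)=C/C[C@@H]1C(=C)CC[C@@H]2C3(COC(C)(C)OC3)CCC[C@@]12C | intermediate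
35 | (12E)-ent-labda-8(17),12,14-triene-18,19-diol | C=C/C(C)=C/C[C@@H]1C(=C)CC[C@@H]2C(CO)(CO)CCC[C@@]12C | intermediate
36 | (12E)-ent-labda-8(17),12,14-triene-18,19-diyl diacetate | C=C/C(C)=C/C[C@@H]1C(=C)CC[C@@H]2C(COC(C)=O)(COC(C)=O)CCC[C@@]12C | target

Total step count: 21. Longest linear sequence: 21 steps (1 to 36). Compounds 3, 7, 22 and 31 are bought and enter directly.

**Steps most likely to fail**

Step 2. Expulsion of a ring alkoxide from the enolate of 2 would open the dioxane and shed acetone, and this β-elimination may outrun the Michael addition. Compound 3 may also polymerise under hydroxide. The fallback sets out from 2 and comes back at 4. Me3SiOTf/Et3N (CH2Cl2, 0 °C) turns 2 into the trimethylsilyl enol ether F1, a neutral nucleophile that has no enolate to eliminate from. A Sc(OTf)3-catalysed Mukaiyama–Michael addition of F1 to 3 (CH2Cl2, −78 °C) gives the silyl enol ether adduct F2. Hydrolysis of F2 on aqueous work-up delivers 4, which is now isolated. With C4 quaternary, KOH/EtOH closes 4 to 5 as in the main route.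

Step 13. The amide enolate may fragment by N–O cleavage (loss of the methoxy group), or alkylation beside quaternary C10 may be too slow, and either process would consume 21. The fallback sets out from 19 and comes back at 24. The carboxylate dianion of 19 (LiN(i-Pr)2, 2.3 equiv, THF, 0 to 40 °C) is allylated with 22 to the α-allyl acid F3 (both C9 epimers). 1-Chloro-N,N,2-trimethylpropenylamine converts F3 under neutral conditions into the acid chloride F4. MeNH(OMe)·HCl and pyridine then give 24, so the N-methoxy-N-methylamide is never enolised.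

Step 16. Proton transfer from C9–H to the new carbanion would give uncyclised, reduced material. Attack of t-BuLi on the N-methoxy group is the other competing process, because the carbonyl group is hindered. The fallback keeps the C7–C8 closure and the reversal of polarity at C7, but uses a more electrophilic acceptor and a single-electron reductant. It sets out from 26 and comes back at 29. i-Bu2AlH (CH2Cl2, −78 °C) reduces the amide to the iodo aldehyde F5. SmI2/HMPA (THF, −78 to 0 °C) then effects an intramolecular Barbier closure to the decal-8-ol F6 (mixture at C8 and C9). Dess–Martin periodinane oxidises F6 to 29.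

**Further compounds**
F1 | step 2 | (2,2-dimethyl-1,3-dioxan-5-ylidene)methyl trimethylsilyl ether | C[Si](C)(C)OC=C1COC(C)(C)OC1
F2 | step 2 | 2,2-dimethyl-5-[3-(trimethylsilyloxy)pent-2-enyl]-1,3-dioxane-5-carbaldehyde | CCC(=CCC1(C=O)COC(C)(C)OC1)O[Si](C)(C)C
F3 | step 13 | 9-allyl acid, 5S,10R, both C9 epimers | C=CCC(C(=O)O)[C@]1(C)CCCC2(COC(C)(C)OC2)[C@H]1CCO[Si](C)(C)C(C)(C)C
F4 | step 13 | 9-allyl acid chloride, both C9 epimers | C=CCC(C(=O)Cl)[C@]1(C)CCCC2(COC(C)(C)OC2)[C@H]1CCO[Si](C)(C)C(C)(C)C
F5 | step 16 | iodo aldehyde, both C9 epimers | C=CCC(C=O)[C@]1(C)CCCC2(COC(C)(C)OC2)[C@H]1CCI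
F6 | step 16 | 9-allyl trans-decal-8-ol acetonide, mixture at C8 and C9 | C=CCC1C(O)CC[C@@H]2C3(COC(C)(C)OC3)CCC[C@@]12C
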